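**Plan**

- Numbering: lactone O1, C2 (carbonyl), C3, C4, C5; C6 is the CH2 from C3 to ring A (3-hydroxy-4-methoxyphenyl), C7 the CH2 from C4 to ring B (3,4-dimethoxyphenyl); the target is the (3R,4R)-trans lactone.
- Retrosynthesis cuts, in this order: the benzyl ether on the ring A phenol, C7–ring B (sp3–sp2 coupling), O1–C5 (lactone closure), C3–C6 (enolate benzylation), C3=C4 (olefination of the oxetane ketone).
- Enabling feature: C4 carries two one-carbon arms, C5 bound to O1 and C7 bound to ring B; with C4 they are the three carbons of an oxetane (C4 = oxetane carbon 3, C5 and C7 = its two CH2 groups), so a carboxyl group at C2 can open that oxetane onto itself.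
- Forward: the oxetane ketone is olefinated with a chiral imide phosphonate and hydrogenated, C3 is benzylated with the ring A bromide, the acid is freed, the lactone (the only ring that has to be made) closes by oxetane opening, ring B is coupled to C7, and the phenol is unmasked.
- Stereochemistry: C3 comes from the oxazolidinone auxiliary in the enolate alkylation; C4 comes from C3, because the two lactones that differ in which CH2 became C5 equilibrate toward trans.

Key step: step 8

Assumption: all five starting materials, the O-benzylated isovanillyl alcohol included, are catalogue compounds.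

**Route**

Step 1
Reactants: 1 (R)-4-benzyloxazolidin-2-one; 2 bromoacetyl bromide
Product: 4 (R)-4-benzyl-3-(2-bromoacetyl)oxazolidin-2-one, via lithium oxazolidinide 3 (not isolated)
Conditions: n-BuLi (1.05 equiv), THF, −78 °C; then 2, −78 → 0 °C
Reagents that add atoms: none
Why: N-acylation of the lithiated oxazolidinone with an acyl bromide is routine, and the acyl bromide carbon is far more electrophilic than the CH2Br carbon, so 3 should be acylated and not alkylated while the auxiliary stereocentre stays untouched.

Step 2
Reactants: 4 (R)-4-benzyl-3-(2-bromoacetyl)oxazolidin-2-one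
Product: 5 diethyl {2-[(R)-4-benzyl-2-oxooxazolidin-3-yl]-2-oxoethyl}phosphonate
Conditions: P(OEt)3 (neat, 3 equiv), 90 °C, EtBr distilled off
Reagents that add atoms: triethyl phosphite, CCOP(OCC)OCC
Why: Michaelis–Arbuzov reaction, in which the phosphite displaces the activated primary bromide next to the imide carbonyl and the ethoxyphosphonium bromide collapses with loss of bromoethane.

Step 3
Reactants: 5 diethyl {2-[(R)-4-benzyl-2-oxooxazolidin-3-yl]-2-oxoethyl}phosphonate; 6 oxetan-3-one
Product: 7 (R)-4-benzyl-3-[2-(oxetan-3-ylidene)acetyl]oxazolidin-2-one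
Conditions: LiCl, i-Pr2NEt, MeCN, 0 °C → rt
Reagents that add atoms: none
Why: Horner–Wadsworth–Emmons olefination under Masamune–Roush conditions should form C3=C4, since the strained ketone is about as electrophilic as an aldehyde, is symmetrical so that no alkene isomers can arise, and the mild amine base spares the imide.

Step 4
Reactants: 7 (R)-4-benzyl-3-[2-(oxetan-3-ylidene)acetyl]oxazolidin-2-one
Product: 8 (R)-4-benzyl-3-[2-(oxetan-3-yl)acetyl]oxazolidin-2-one
Conditions: H2 (1 atm), 10% Pd/C, EtOAc, rt
Reagents that add atoms: none
Why: heterogeneous catalytic hydrogenation of a strained, conjugated exocyclic alkene is fast at 1 atm, the oxetane and the C-benzyl group of the auxiliary are not hydrogenolysed, and the new sp3 carbon (future C4) bears two identical CH2O arms and is not yet a stereocentre.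

Step 5
Reactants: 9 3-benzyloxy-4-methoxybenzyl alcohol
Product: 10 3-benzyloxy-4-methoxybenzyl bromide
Conditions: PBr3 (0.4 equiv), Et2O, 0 °C; used without storage
Reagents that add atoms: phosphorus tribromide, BrP(Br)Br
Why: standard conversion of a benzylic alcohol into its bromide through the phosphite ester, with the aryl ethers stable to the short cold reaction and the electron-rich bromide used at once because it tends to self-condense on storage.

Step 6
Reactants: 8 (R)-4-benzyl-3-[2-(oxetan-3-yl)acetyl]oxazolidin-2-one; 10 3-benzyloxy-4-methoxybenzyl bromide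
Product: 12 (R)-4-benzyl-3-[(R)-3-(3-benzyloxy-4-methoxyphenyl)-2-(oxetan-3-yl)propanoyl]oxazolidin-2-one, via sodium enolate 11 (not isolated)
Conditions: NaN(SiMe3)2 (1.1 equiv), THF, −78 °C; then 10 (1.5 equiv), −78 → −40 °C
Reagents that add atoms: none
Why: Evans asymmetric alkylation, in which the chelated sodium Z enolate 11 offers the reactive benzylic bromide the face opposite to the benzyl group of the (R)-auxiliary, forming the C3–C6 bond with the R configuration at the future C3, while the oxetane is inert to the amide base at −78 °C.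

Step 7
Reactants: 12 (R)-4-benzyl-3-[(R)-3-(3-benzyloxy-4-methoxyphenyl)-2-(oxetan-3-yl)propanoyl]oxazolidin-2-one
Product: 15 (R)-3-(3-benzyloxy-4-methoxyphenyl)-2-(oxetan-3-yl)propanoic acid, via lithium peroxycarboxylate 13 (not isolated), via lithium carboxylate 14 (not isolated)
Conditions: LiOH·H2O (2 equiv), 30% H2O2 (4 equiv), THF/H2O 3:1, 0 °C; aq Na2SO3; CH2Cl2 wash of the basic phase (returns 1); aq NaHSO4 to pH 3–4, 0 °C, EtOAc; used at once
Reagents that add atoms: hydrogen peroxide, OO
Why: hydroperoxide cleavage of an N-acyl oxazolidinone, in which the small and strongly nucleophilic LiOOH attacks the exocyclic carbonyl even of a branched acyl group, sulfite reduces peracid salt 13 to carboxylate 14, the oxetane survives the basic medium, C3 is not epimerised at 0 °C, and cold acidification with a non-nucleophilic acid frees the acid (any ring opening that starts here only anticipates step 8).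

Step 8
Reactants: 15 (R)-3-(3-benzyloxy-4-methoxyphenyl)-2-(oxetan-3-yl)propanoic acid
Product: 17 (3R,4S)-3-(3-benzyloxy-4-methoxybenzyl)-4-(hydroxymethyl)dihydrofuran-2(3H)-one (trans), via cis lactone 16 (not isolated)
Conditions: TsOH·H2O (10 mol %), H2O (2 equiv), toluene/1,4-dioxane 4:1 (0.02 M), 60 °C
Reagents that add atoms: none
Why: The sulfonic acid protonates the oxetane oxygen and the neighbouring carboxyl oxygen attacks one ring CH2 from the backside, an intramolecular SN2 opening that trades the strain of the four-membered ring for the O1–C5 bond and releases the other CH2 as the C7 alcohol; the closest known reaction type is the isomerisation of oxetane-carboxylic acids into hydroxymethyl γ-lactones. The lactone is the only ring closed, and it closes in the 5-exo-tet mode. C4 is the only new stereocentre; its configuration depends on which of the two diastereotopic CH2 groups becomes C5, and it is controlled by the existing C3 centre because the arylmethyl group on C3 and the hydroxymethyl group on C4 prefer to sit trans on the five-membered ring. The choice is made under thermodynamic control, since cis lactone 16 and trans lactone 17 should interconvert under the acid by translactonisation through the free hydroxymethyl group or through the ring-opened dihydroxy acid (in which C4 carries two identical arms), so material that closed on the wrong arm should drain into 17. Two selectivities are needed: O-alkylation of the carboxyl group over C-alkylation of the electron-rich ring A, secured by the faster five-ring closure of the nearer nucleophile, and retention at C3, secured by the absence of base so that the lactone is never enolised.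

Step 9
Reactants: 17 (3R,4S)-3-(3-benzyloxy-4-methoxybenzyl)-4-(hydroxymethyl)dihydrofuran-2(3H)-one
Product: 18 (3R,4R)-3-(3-benzyloxy-4-methoxybenzyl)-4-(bromomethyl)dihydrofuran-2(3H)-one
Conditions: CBr4, PPh3, CH2Cl2, 0 °C → rt
Reagents that add atoms: carbon tetrabromide, BrC(Br)(Br)Br
Why: Appel reaction, in which bromide displaces the alkoxyphosphonium ion at the primary C7 under neutral conditions, so neither the lactone nor C3 and C4 are affected (the descriptor at C4 changes only through the priority rules).

Step 10
Reactants: 18 (3R,4R)-3-(3-benzyloxy-4-methoxybenzyl)-4-(bromomethyl)dihydrofuran-2(3H)-one; 19 4-bromo-1,2-dimethoxybenzene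
Product: 20 (3R,4R)-3-(3-benzyloxy-4-methoxybenzyl)-4-(3,4-dimethoxybenzyl)dihydrofuran-2(3H)-one
Conditions: NiI2 (10 mol %), 4,4'-di-tert-butyl-2,2'-bipyridine (10 mol %), NaI (25 mol %), pyridine (10 mol %), Zn dust (2 equiv), DMPU, 60 °C
Reagents that add atoms: none
Why: nickel-catalysed reductive cross-electrophile coupling of an aryl bromide with a primary alkyl bromide, in which zerovalent nickel inserts into the aryl–Br bond, the arylnickel species captures the C7 radical formed by halogen abstraction, reductive elimination forms C7–ring B and Zn returns the catalyst to its low-valent state; esters and benzyl ethers are tolerated, no strong base is present, and C4 lies next to but not at the radical centre and so keeps its configuration.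

Step 11
Reactants: 20 (3R,4R)-3-(3-benzyloxy-4-methoxybenzyl)-4-(3,4-dimethoxybenzyl)dihydrofuran-2(3H)-one
Product: 21 prestegane A, (3R,4R)-4-(3,4-dimethoxybenzyl)-3-(3-hydroxy-4-methoxybenzyl)dihydrofuran-2(3H)-one
Conditions: H2 (1 atm), 10% Pd/C, EtOAc/EtOH, rt
Reagents that add atoms: none
Why: hydrogenolysis of the aryl benzyl ether over palladium on carbon under neutral conditions should free the phenol without touching the lactone, the methyl ethers or the two stereocentres.

**Compound list**

1 | (R)-4-benzyloxazolidin-2-one | O=C1N[C@H](Cc2ccccc2)CO1 | starting material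
2 | bromoacetyl bromide | O=C(Br)CBr | starting material
3 | lithium (R)-4-benzyl-2-oxooxazolidin-3-ide | [Li+].O=C1[N-][C@H](Cc2ccccc2)CO1 | intermediate
4 | (R)-4-benzyl-3-(2-bromoacetyl)oxazolidin-2-one | O=C(CBr)N1[C@H](Cc2ccccc2)COC1=O | intermediate
5 | diethyl {2-[(R)-4-benzyl-2-oxooxazolidin-3-yl]-2-oxoethyl}phosphonate | CCOP(=O)(OCC)CC(=O)N1[C@H](Cc2ccccc2)COC1=O | intermediate
6 | oxetan-3-one | O=C1COC1 | starting material
7 | (R)-4-benzyl-3-[2-(oxetan-3-ylidene)acetyl]oxazolidin-2-one | O=C(C=C1COC1)N1[C@H](Cc2ccccc2)COC1=O | intermediate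
8 | (R)-4-benzyl-3-[2-(oxetan-3-yl)acetyl]oxazolidin-2-one | O=C(CC1COC1)N1[C@H](Cc2ccccc2)COC1=O | intermediate
9 | 3-benzyloxy-4-methoxybenzyl alcohol | COc1ccc(CO)cc1OCc1ccccc1 | starting material
10 | 3-benzyloxy-4-methoxybenzyl bromide | COc1ccc(CBr)cc1OCc1ccccc1 | intermediate
11 | sodium (Z)-1-[(R)-4-benzyl-2-oxooxazolidin-3-yl]-2-(oxetan-3-yl)ethen-1-olate (sodium enolate of 8) | [Na+].[O-]/C(=C\C1COC1)N1[C@H](Cc2ccccc2)COC1=O | intermediate
12 | (R)-4-benzyl-3-[(R)-3-(3-benzyloxy-4-methoxyphenyl)-2-(oxetan-3-yl)propanoyl]oxazolidin-2-one | COc1ccc(C[C@H](C2COC2)C(=O)N2[C@H](Cc3ccccc3)COC2=O)cc1OCc1ccccc1 | intermediate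
13 | lithium (R)-3-(3-benzyloxy-4-methoxyphenyl)-2-(oxetan-3-yl)propaneperoxoate | [Li+].[O-]OC(=O)[C@H](Cc1ccc(OC)c(OCc2ccccc2)c1)C1COC1 | intermediate
14 | lithium (R)-3-(3-benzyloxy-4-methoxyphenyl)-2-(oxetan-3-yl)propanoate | [Li+].[O-]C(=O)[C@H](Cc1ccc(OC)c(OCc2ccccc2)c1)C1COC1 | intermediate
15 | (R)-3-(3-benzyloxy-4-methoxyphenyl)-2-(oxetan-3-yl)propanoic acid | OC(=O)[C@H](Cc1ccc(OC)c(OCc2ccccc2)c1)C1COC1 | intermediate
16 | (3R,4R)-3-(3-benzyloxy-4-methoxybenzyl)-4-(hydroxymethyl)dihydrofuran-2(3H)-one (cis) | COc1ccc(C[C@H]2C(=O)OC[C@H]2CO)cc1OCc1ccccc1 | intermediate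
17 | (3R,4S)-3-(3-benzyloxy-4-methoxybenzyl)-4-(hydroxymethyl)dihydrofuran-2(3H)-one (trans) | COc1ccc(C[C@H]2C(=O)OC[C@@H]2CO)cc1OCc1ccccc1 | intermediate
18 | (3R,4R)-3-(3-benzyloxy-4-methoxybenzyl)-4-(bromomethyl)dihydrofuran-2(3H)-one (trans) | COc1ccc(C[C@H]2C(=O)OC[C@@H]2CBr)cc1OCc1ccccc1 | intermediate
19 | 4-bromo-1,2-dimethoxybenzene | COc1ccc(Br)cc1OC | starting material
20 | (3R,4R)-3-(3-benzyloxy-4-methoxybenzyl)-4-(3,4-dimethoxybenzyl)dihydrofuran-2(3H)-one | COc1ccc(C[C@H]2C(=O)OC[C@@H]2Cc2ccc(OC)c(OC)c2)cc1OCc1ccccc1 | intermediate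
21 | prestegane A, (3R,4R)-4-(3,4-dimethoxybenzyl)-3-(3-hydroxy-4-methoxybenzyl)dihydrofuran-2(3H)-one | COc1ccc(C[C@H]2C(=O)OC[C@@H]2Cc2ccc(OC)c(OC)c2)cc1O | target

**Step count and risks**

Total step count: 11. Longest linear sequence: 10 steps (steps 1–4 and 6–11, from 1 to 21); step 5 is the one-step side branch.

Step 8. The exchange between the two lactones may be too slow, or the equilibrium may leave a sizeable share of the cis lactone, and ring A may be alkylated by the protonated oxetane. The fallback sets out from 12 and comes back at 18. It moves the arm selection to an irreversible, catalyst-controlled opening by an external halide. Imide 12 would be treated with TMSBr and a chiral squaramide hydrogen-bond-donor catalyst at low temperature (enantioselective bromide opening of 3-substituted oxetanes is a known reaction type). The catalyst enantiomer is chosen so that bromide enters the CH2 that becomes C7, giving (R)-4-benzyl-3-[(2R,3R)-2-(3-benzyloxy-4-methoxybenzyl)-4-bromo-3-(trimethylsilyloxymethyl)butanoyl]oxazolidin-2-one F1. TsOH·H2O in wet THF would then cleave the silyl ether to (R)-4-benzyl-3-[(2R,3R)-2-(3-benzyloxy-4-methoxybenzyl)-4-bromo-3-(hydroxymethyl)butanoyl]oxazolidin-2-one F2. Its C5 hydroxyl should close onto the imide carbonyl and expel auxiliary 1, which delivers bromide 18 directly and makes steps 7 and 9 unnecessary.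

Step 10. Dimerisation or reduction of the alkyl bromide may outrun the cross-coupling, because the electron-rich aryl bromide adds slowly to nickel. The fallback sets out from 18 and comes back at 20. It separates the two events into a preformed nucleophile and a palladium-catalysed Negishi coupling. Zinc insertion (activated Zn dust, LiCl, THF, 50 °C) would give {[(3R,4R)-4-(3-benzyloxy-4-methoxybenzyl)-5-oxotetrahydrofuran-3-yl]methyl}zinc bromide F3. This would be coupled with 19 under Pd(OAc)2 and the biarylphosphine SPhos in THF to give 20; the lactone is tolerated by the organozinc.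

Step 7. Hydroxide may attack the ring carbonyl of the doubly branched imide, opening the auxiliary instead of releasing it, and the oxetane may open in an uncontrolled way during acidification. The fallback sets out from 12 and comes back at 15. The auxiliary would be removed reductively with LiBH4 (Et2O, 1 equiv H2O, 0 °C) to give (R)-3-(3-benzyloxy-4-methoxyphenyl)-2-(oxetan-3-yl)propan-1-ol F4. Dess–Martin oxidation (NaHCO3-buffered CH2Cl2) would give (R)-3-(3-benzyloxy-4-methoxyphenyl)-2-(oxetan-3-yl)propanal F5, used crude to protect C3. Pinnick oxidation (NaClO2, NaH2PO4, 2-methyl-2-butene, t-BuOH/H2O) would then give acid 15 without a strongly basic or strongly acidic stage.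

**Further compounds**

F1 | step 8 | (R)-4-benzyl-3-[(2R,3R)-2-(3-benzyloxy-4-methoxybenzyl)-4-bromo-3-(trimethylsilyloxymethyl)butanoyl]oxazolidin-2-one | COc1ccc(C[C@@H](C(=O)N2[C@H](Cc3ccccc3)COC2=O)[C@H](CO[Si](C)(C)C)CBr)cc1OCc1ccccc1
F2 | step 8 | (R)-4-benzyl-3-[(2R,3R)-2-(3-benzyloxy-4-methoxybenzyl)-4-bromo-3-(hydroxymethyl)butanoyl]oxazolidin-2-one | COc1ccc(C[C@@H](C(=O)N2[C@H](Cc3ccccc3)COC2=O)[C@H](CO)CBr)cc1OCc1ccccc1
F3 | step 10 | {[(3R,4R)-4-(3-benzyloxy-4-methoxybenzyl)-5-oxotetrahydrofuran-3-yl]methyl}zinc bromide | COc1ccc(C[C@H]2C(=O)OC[C@@H]2C[Zn]Br)cc1OCc1ccccc1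
F4 | step 7 | (R)-3-(3-benzyloxy-4-methoxyphenyl)-2-(oxetan-3-yl)propan-1-ol | OC[C@H](Cc1ccc(OC)c(OCc2ccccc2)c1)C1COC1
F5 | step 7 | (R)-3-(3-benzyloxy-4-methoxyphenyl)-2-(oxetan-3-yl)propanal | O=C[C@H](Cc1ccc(OC)c(OCc2ccccc2)c1)C1COC1
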